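A direct plan would build chalcone A2 from 2',6'-dihydroxy-4'-methoxyacetophenone A1 by Claisen–Schmidt condensation and close it oxidatively to the 5-hydroxy-7-methoxyflavone A3, with the 4'-OH held as a MOM ether. O-Prenylation of the 5-OH would give the prenyl ether A4, a Claisen–Cope sequence would move the prenyl group to C8, and acid would remove the acetal.
Its weakest steps would be:
- the O-alkylation of the 5-OH, because this phenol is chelated to C4=O and poorly nucleophilic;
- the O-to-C8 prenyl transfer, because it must pass through C6 and could stop there, so the C8 regiochemistry would rest on a migration;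
- the protection and deprotection of the 4'-OH, which would add length without adding complexity.

The route rests on cutting the pyranone ring (O1, C2, C3, C4, C4a, C8a) at three bonds: C4a–C4, C4–C3 and O1–C2. C4 is a single carbon between an aryl carbon and an alkyne-derived carbon, so the ring should arise in one Pd-catalysed carbonylative annulation from an o-iodophenol, carbon monoxide and an arylacetylene. The iodophenol already carries the prenyl group at the future C8, placed by two directed ortho-metalations of symmetric 3,5-dimethoxyphenol. No chelated phenol has to be alkylated and no prenyl group has to migrate. The two remaining O-alkyl groups (5-OMe, 4'-O-iPr) should fall in one BCl3 treatment.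

Key step: step 7

Assumption: the target has no stereocentre and its only alkene (the prenyl double bond) has no E/Z isomers, so the SMILES defines one achiral compound and no stereoselective step is needed.

**Route**

Step 1
Reactants: 1, 3,5-dimethoxyphenol; 2, chloromethyl methyl ether
Product: 3 1,3-dimethoxy-5-(methoxymethoxy)benzene
Conditions: MOMCl, iPr2NEt, CH2Cl2, 0 °C → rt
Reagents that add atoms: chloromethyl methyl ether, COCCl
Why: Williamson-type O-alkylation of the only phenol gives the MOM acetal, which is the chelating directing group for both metalations that follow.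

Step 2
Reactants: 3, 1,3-dimethoxy-5-(methoxymethoxy)benzene; 4, prenyl bromide (1-bromo-3-methylbut-2-ene)
Product: 6 1,5-dimethoxy-3-(methoxymethoxy)-2-(3-methylbut-2-en-1-yl)benzene, via aryllithium 5 (not isolated)
Conditions: n-BuLi, THF, 0 °C; then CuBr·SMe2 (10 mol%), prenyl bromide, –78 °C → rt
Reagents that add atoms: prenyl bromide, CC(C)=CCBr
Why: Directed ortho-metalation: the chelating OMOM group together with a flanking OMe should direct n-BuLi to a position between OMOM and OMe (C4 and C6 of 3, equivalent by symmetry) rather than to C2 between the two weaker OMe donors, and copper-catalysed SN2 allylation of aryllithium 5 should give the linear prenyl arene.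

Step 3
Reactants: 6, 1,5-dimethoxy-3-(methoxymethoxy)-2-(3-methylbut-2-en-1-yl)benzene; 7, iodine
Product: 9 2-iodo-1,5-dimethoxy-3-(methoxymethoxy)-4-(3-methylbut-2-en-1-yl)benzene, via aryllithium 8 (not isolated)
Conditions: n-BuLi, THF, –20 → 0 °C; then I2, THF, –78 °C; aq. Na2S2O3
Reagents that add atoms: iodine, II
Why: Second directed ortho-metalation: the only remaining position ortho to OMOM lies between OMOM and OMe and should be lithiated by complex-induced proximity in preference to the benzylic–allylic CH2 and to the position between the two methoxy groups, and aryllithium 8 should be iodinated at –78 °C faster than iodine reacts with the alkene.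

Step 4
Reactants: 9, 2-iodo-1,5-dimethoxy-3-(methoxymethoxy)-4-(3-methylbut-2-en-1-yl)benzene
Product: 10 2-iodo-3,5-dimethoxy-6-(3-methylbut-2-en-1-yl)phenol
Conditions: conc. HCl (cat.), MeOH, rt
Reagents that add atoms: none
Why: Acid-catalysed acetal exchange with methanol (MOM cleavage) frees the phenol ortho to iodine under conditions mild enough that the neighbouring prenyl group should not cyclise onto it.

Step 5
Reactants: 11, 4-hydroxy-2-methoxybenzaldehyde; 12, 2-bromopropane
Product: 13 2-methoxy-4-(propan-2-yloxy)benzaldehyde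
Conditions: 2-bromopropane, K2CO3, DMF, 60 °C
Reagents that add atoms: 2-bromopropane, CC(C)Br
Why: Williamson ether synthesis (SN2) at the only phenol installs an isopropyl ether that is stable to base, amine and Pd/CO and is cleaved by BCl3 together with the 5-OMe at the end.

Step 6
Reactants: 13, 2-methoxy-4-(propan-2-yloxy)benzaldehyde; 14, dimethyl (1-diazo-2-oxopropyl)phosphonate
Product: 15 1-ethynyl-2-methoxy-4-(propan-2-yloxy)benzene
Conditions: Ohira–Bestmann reagent, K2CO3, MeOH, rt
Reagents that add atoms: dimethyl (1-diazo-2-oxopropyl)phosphonate, CC(=O)C(=[N+]=[N-])P(=O)(OC)OC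
Why: Seyferth–Gilbert homologation with the Ohira–Bestmann reagent: methanolysis gives dimethyl (diazomethyl)phosphonate, whose anion converts the non-enolisable aldehyde into the terminal alkyne by Horner–Wadsworth–Emmons addition, loss of N2 and 1,2-hydride shift.

Step 7
Reactants: 10, 2-iodo-3,5-dimethoxy-6-(3-methylbut-2-en-1-yl)phenol; 15, 1-ethynyl-2-methoxy-4-(propan-2-yloxy)benzene; 16, carbon monoxide
Product: 19 5,7-dimethoxy-2-[2-methoxy-4-(propan-2-yloxy)phenyl]-8-(3-methylbut-2-en-1-yl)-4H-chromen-4-one, via ynone 17 (not isolated), via enaminone 18 (not isolated)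
Conditions: PdCl2(dppf) (5 mol%), CO (20 bar), Et2NH, 120 °C, autoclave
Reagents that add atoms: carbon monoxide, [C-]#[O+]
Why: Pd(0) should insert into the C–I bond of 10, take up CO to give an aroyl–Pd(II) species and couple it with the amine-activated alkyne 15 to give ynone 17 (bonds C4a–C4 and C4–C3); Et2NH should then add to 17 to give enaminone 18, whose C2 is attacked by the phenol O1 with loss of the amine (bond O1–C2). The closest known reaction type is the carbonylative Sonogashira annulation of o-iodophenols with terminal alkynes to flavones. The pyranone ring closes in a formal 6-endo-dig mode, in detail a 6-endo-trig addition–elimination on 18, and no stereocentre is formed. CO insertion must outrun direct alkynylation, which would end in a 2-arylbenzofuran: CO pressure, the absence of copper and the electron-rich, doubly ortho-substituted aryl–Pd bond favour insertion. The 6-endo closure must win over 5-exo closure to an aurone: in 18 only C2 is electrophilic. The regiochemistry is fixed because 10 has a single phenol, ortho to the iodine, and the trisubstituted prenyl alkene, meta to the C–Pd carbon, has no feasible Heck pathway.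

Step 8
Reactants: 19, 5,7-dimethoxy-2-[2-methoxy-4-(propan-2-yloxy)phenyl]-8-(3-methylbut-2-en-1-yl)-4H-chromen-4-one
Product: 20 5-hydroxy-2-(4-hydroxy-2-methoxyphenyl)-7-methoxy-8-(3-methylbut-2-en-1-yl)-4H-chromen-4-one
Conditions: BCl3 (1 M in CH2Cl2, 4 equiv), CH2Cl2, –78 → –10 °C; then H2O, 0 °C
Reagents that add atoms: none
Why: Lewis-acid ether cleavage: BCl3 chelated between C4=O and the peri 5-OMe should cleave that methyl ether selectively over the unchelated 7- and 2'-OMe groups, the secondary isopropyl ether should be cleaved at the same temperature, and the prenyl group, flanked by OMe and the ring oxygen, has no free phenol to cyclise onto.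

**Compound list**

1 | 3,5-dimethoxyphenol | COc1cc(O)cc(OC)c1 | starting material
2 | chloromethyl methyl ether | COCCl | starting material
3 | 1,3-dimethoxy-5-(methoxymethoxy)benzene | COCOc1cc(OC)cc(OC)c1 | intermediate
4 | prenyl bromide (1-bromo-3-methylbut-2-ene) | CC(C)=CCBr | starting material
5 | [2,4-dimethoxy-6-(methoxymethoxy)phenyl]lithium | [Li]c1c(OC)cc(OC)cc1OCOC | intermediate
6 | 1,5-dimethoxy-3-(methoxymethoxy)-2-(3-methylbut-2-en-1-yl)benzene | COCOc1cc(OC)cc(OC)c1CC=C(C)C | intermediate
7 | iodine | II | starting material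
8 | [4,6-dimethoxy-2-(methoxymethoxy)-3-(3-methylbut-2-en-1-yl)phenyl]lithium | [Li]c1c(OC)cc(OC)c(CC=C(C)C)c1OCOC | intermediate
9 | 2-iodo-1,5-dimethoxy-3-(methoxymethoxy)-4-(3-methylbut-2-en-1-yl)benzene | COCOc1c(I)c(OC)cc(OC)c1CC=C(C)C | intermediate
10 | 2-iodo-3,5-dimethoxy-6-(3-methylbut-2-en-1-yl)phenol | Oc1c(I)c(OC)cc(OC)c1CC=C(C)C | intermediate
11 | 4-hydroxy-2-methoxybenzaldehyde | COc1cc(O)ccc1C=O | starting material
12 | 2-bromopropane | CC(C)Br | starting material
13 | 2-methoxy-4-(propan-2-yloxy)benzaldehyde | COc1cc(OC(C)C)ccc1C=O | intermediate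
14 | dimethyl (1-diazo-2-oxopropyl)phosphonate | CC(=O)C(=[N+]=[N-])P(=O)(OC)OC | starting material
15 | 1-ethynyl-2-methoxy-4-(propan-2-yloxy)benzene | C#Cc1ccc(OC(C)C)cc1OC | intermediate
16 | carbon monoxide | [C-]#[O+] | starting material
17 | 1-[2-hydroxy-4,6-dimethoxy-3-(3-methylbut-2-en-1-yl)phenyl]-3-[2-methoxy-4-(propan-2-yloxy)phenyl]prop-2-yn-1-one | COc1cc(OC(C)C)ccc1C#CC(=O)c1c(O)c(CC=C(C)C)c(OC)cc1OC | intermediate
18 | 3-(diethylamino)-1-[2-hydroxy-4,6-dimethoxy-3-(3-methylbut-2-en-1-yl)phenyl]-3-[2-methoxy-4-(propan-2-yloxy)phenyl]prop-2-en-1-one (alkene geometry not defined) | CCN(CC)C(=CC(=O)c1c(O)c(CC=C(C)C)c(OC)cc1OC)c1ccc(OC(C)C)cc1OC | intermediate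
19 | 5,7-dimethoxy-2-[2-methoxy-4-(propan-2-yloxy)phenyl]-8-(3-methylbut-2-en-1-yl)-4H-chromen-4-one | COc1cc(OC(C)C)ccc1-c1cc(=O)c2c(OC)cc(OC)c(CC=C(C)C)c2o1 | intermediate
20 | 5-hydroxy-2-(4-hydroxy-2-methoxyphenyl)-7-methoxy-8-(3-methylbut-2-en-1-yl)-4H-chromen-4-one | COc1cc(O)ccc1-c1cc(=O)c2c(O)cc(OC)c(CC=C(C)C)c2o1 | target

**Total step count:** 8
**Longest linear sequence:** 6 steps (1 → 3 → 6 → 9 → 10 → 19 → 20; steps 5 and 6 make the alkyne branch)

**Steps most likely to fail**

Step 7. Direct alkynylation without CO uptake, aminocarbonylation of the aroyl–Pd species by diethylamine, or slow oxidative addition at the hindered iodide could divert the annulation. The fallback would set out from 9 and come back at 17, building the ynone by carbonyl addition instead of carbonylation. Iodine–lithium exchange of 9 with n-BuLi in THF at –78 °C would regenerate aryllithium 8, and DMF would convert it into 4,6-dimethoxy-2-(methoxymethoxy)-3-(3-methylbut-2-en-1-yl)benzaldehyde F1. Alkyne 15 would be deprotonated with n-BuLi to {[2-methoxy-4-(propan-2-yloxy)phenyl]ethynyl}lithium F2, which would add to F1 to give racemic 1-[4,6-dimethoxy-2-(methoxymethoxy)-3-(3-methylbut-2-en-1-yl)phenyl]-3-[2-methoxy-4-(propan-2-yloxy)phenyl]prop-2-yn-1-ol F3. MnO2 in CH2Cl2 would oxidise F3 to the O-MOM ynone 1-[4,6-dimethoxy-2-(methoxymethoxy)-3-(3-methylbut-2-en-1-yl)phenyl]-3-[2-methoxy-4-(propan-2-yloxy)phenyl]prop-2-yn-1-one F4, and HCl in MeOH would remove the acetal to give 17. Et2NH in EtOH would then close 17 to 19 through 18.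

Step 3. Deprotonation at the benzylic–allylic CH2 of the prenyl group, or at the position between the two methoxy groups, could compete with lithiation next to OMOM. The fallback would set out from 3 and come back at 10, placing the iodine before the prenyl group. Lithiation of 3 to aryllithium 5 and quenching with iodine 7 would give 2-iodo-1,5-dimethoxy-3-(methoxymethoxy)benzene F5, and HCl in MeOH would give 2-iodo-3,5-dimethoxyphenol F6. O-Alkylation with prenyl bromide 4 and K2CO3 in acetone would give 2-iodo-1,5-dimethoxy-3-[(3-methylbut-2-en-1-yl)oxy]benzene F7. A montmorillonite K10-mediated [1,3] O-to-C shift of the prenyl group to the only free ortho position would then give 10.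

Step 8. HCl addition to the prenyl alkene, cationic closure of the side chain onto O7 with loss of its methyl group, or incomplete cleavage of one of the two ethers could spoil the last step. The fallback would set out from 11 and come back at 20, replacing the isopropyl ether by an acetal and the BCl3 treatment by a neutral, chelation-driven demethylation. Chloromethyl methyl ether 2 and iPr2NEt would convert 11 into 2-methoxy-4-(methoxymethoxy)benzaldehyde F8, and the Ohira–Bestmann reagent 14 would give 1-ethynyl-2-methoxy-4-(methoxymethoxy)benzene F9. The annulation of F9 with 10 and carbon monoxide 16 under the conditions of step 7 would pass through the ynone 1-[2-hydroxy-4,6-dimethoxy-3-(3-methylbut-2-en-1-yl)phenyl]-3-[2-methoxy-4-(methoxymethoxy)phenyl]prop-2-yn-1-one F10 and the enaminone 3-(diethylamino)-1-[2-hydroxy-4,6-dimethoxy-3-(3-methylbut-2-en-1-yl)phenyl]-3-[2-methoxy-4-(methoxymethoxy)phenyl]prop-2-en-1-one F11. It would give 5,7-dimethoxy-2-[2-methoxy-4-(methoxymethoxy)phenyl]-8-(3-methylbut-2-en-1-yl)-4H-chromen-4-one F12. HCl in MeOH at rt would then give 2-(4-hydroxy-2-methoxyphenyl)-5,7-dimethoxy-8-(3-methylbut-2-en-1-yl)-4H-chromen-4-one F13, and MgI2·OEt2 in toluene at 80 °C would cleave only the chelated 5-OMe to give 20.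

**Further compounds**

F1 | step 7 | 4,6-dimethoxy-2-(methoxymethoxy)-3-(3-methylbut-2-en-1-yl)benzaldehyde | COCOc1c(C=O)c(OC)cc(OC)c1CC=C(C)C
F2 | step 7 | {[2-methoxy-4-(propan-2-yloxy)phenyl]ethynyl}lithium | [Li]C#Cc1ccc(OC(C)C)cc1OC
F3 | step 7 | rac-1-[4,6-dimethoxy-2-(methoxymethoxy)-3-(3-methylbut-2-en-1-yl)phenyl]-3-[2-methoxy-4-(propan-2-yloxy)phenyl]prop-2-yn-1-ol | COCOc1c(C(O)C#Cc2ccc(OC(C)C)cc2OC)c(OC)cc(OC)c1CC=C(C)C
F4 | step 7 | 1-[4,6-dimethoxy-2-(methoxymethoxy)-3-(3-methylbut-2-en-1-yl)phenyl]-3-[2-methoxy-4-(propan-2-yloxy)phenyl]prop-2-yn-1-one | COCOc1c(C(=O)C#Cc2ccc(OC(C)C)cc2OC)c(OC)cc(OC)c1CC=C(C)C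
F5 | step 3 | 2-iodo-1,5-dimethoxy-3-(methoxymethoxy)benzene | COCOc1cc(OC)cc(OC)c1I
F6 | step 3 | 2-iodo-3,5-dimethoxyphenol | COc1cc(O)c(I)c(OC)c1
F7 | step 3 | 2-iodo-1,5-dimethoxy-3-[(3-methylbut-2-en-1-yl)oxy]benzene | COc1cc(OC)c(I)c(OCC=C(C)C)c1
F8 | step 8 | 2-methoxy-4-(methoxymethoxy)benzaldehyde | COCOc1ccc(C=O)c(OC)c1
F9 | step 8 | 1-ethynyl-2-methoxy-4-(methoxymethoxy)benzene | C#Cc1ccc(OCOC)cc1OC
F10 | step 8 | 1-[2-hydroxy-4,6-dimethoxy-3-(3-methylbut-2-en-1-yl)phenyl]-3-[2-methoxy-4-(methoxymethoxy)phenyl]prop-2-yn-1-one | COCOc1ccc(C#CC(=O)c2c(O)c(CC=C(C)C)c(OC)cc2OC)c(OC)c1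
F11 | step 8 | 3-(diethylamino)-1-[2-hydroxy-4,6-dimethoxy-3-(3-methylbut-2-en-1-yl)phenyl]-3-[2-methoxy-4-(methoxymethoxy)phenyl]prop-2-en-1-one (alkene geometry not defined) | CCN(CC)C(=CC(=O)c1c(O)c(CC=C(C)C)c(OC)cc1OC)c1ccc(OCOC)cc1OC
F12 | step 8 | 5,7-dimethoxy-2-[2-methoxy-4-(methoxymethoxy)phenyl]-8-(3-methylbut-2-en-1-yl)-4H-chromen-4-one | COCOc1ccc(-c2cc(=O)c3c(OC)cc(OC)c(CC=C(C)C)c3o2)c(OC)c1
F13 | step 8 | 2-(4-hydroxy-2-methoxyphenyl)-5,7-dimethoxy-8-(3-methylbut-2-en-1-yl)-4H-chromen-4-one | COc1cc(O)ccc1-c1cc(=O)c2c(OC)cc(OC)c(CC=C(C)C)c2o1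
A1 | direct plan | 2',6'-dihydroxy-4'-methoxyacetophenone | CC(=O)c1c(O)cc(OC)cc1O
A2 | direct plan | (E)-1-(2,6-dihydroxy-4-methoxyphenyl)-3-[2-methoxy-4-(methoxymethoxy)phenyl]prop-2-en-1-one | COCOc1ccc(/C=C/C(=O)c2c(O)cc(OC)cc2O)c(OC)c1
A3 | direct plan | 5-hydroxy-7-methoxy-2-[2-methoxy-4-(methoxymethoxy)phenyl]-4H-chromen-4-one | COCOc1ccc(-c2cc(=O)c3c(O)cc(OC)cc3o2)c(OC)c1
A4 | direct plan | 7-methoxy-2-[2-methoxy-4-(methoxymethoxy)phenyl]-5-[(3-methylbut-2-en-1-yl)oxy]-4H-chromen-4-one | COCOc1ccc(-c2cc(=O)c3c(OCC=C(C)C)cc(OC)cc3o2)c(OC)c1
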